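**Retrosynthetic overview**
1. Target 33 is six oxygenated benzene rings A–F joined by five diaryl ether oxygens; the last step frees all fifteen hydroxyls from pentadecamethyl ether 32.
2. The ethers B–C, C–D and D–E are each cut at the aryl carbon that has no flanking methoxy groups: three copper-catalysed couplings of a di-ortho-substituted phenol (20, 24, 29) with an aryl halide (22, 27, 31), a benzyl ether masking each next phenol. The E–F ether is pre-formed by Chan–Lam coupling.
3. The feature the strategy rests on: ring B carries the ring A ether oxygen on C1 between C2–H and C6–H, meta to the C3 oxygen, with C4 and C5 oxygenated, i.e. a resorcinol monoether. Cutting C2–C3, C1–C6 and C3–C4 gives aryl ynol ether 5 and the dioxygenated vinylketene from diazo enone 13 (Danheiser benzannulation).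
4. Ring order: ring B is the only ring built (step 7); rings A, C, D, E and F enter as aromatic building blocks (1, 21, 25, 30).

Key step: step 7

Assumption: 2,4,6-trimethoxyphenol (1) and 2,3,4-trimethoxyphenol (25) are taken as purchasable catalogue phenols. The target has no stereocentre, so stereochemistry matters only as alkene geometry in intermediates. In each ring C1 is the carbon bearing the ether oxygen that points towards ring A; in ring D, C2 bears the oxygen to ring E.

**Route**

Step 1
Reactants: 1 2,4,6-trimethoxyphenol; 2 trichloroethylene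
Product: 3 (E)-2-[(1,2-dichloroethenyl)oxy]-1,3,5-trimethoxybenzene
Conditions: K2CO3, DMF, 70 °C, N2
Reagents that add atoms: none
Why: K2CO3 turns trichloroethylene into dichloroacetylene in situ and the phenoxide of 1 adds to it with anti protonation (the established addition route to aryl (E)-1,2-dichlorovinyl ethers), the small linear electrophile being accessible even to a di-ortho-substituted phenoxide.

Step 2
Reactants: 3 (E)-2-[(1,2-dichloroethenyl)oxy]-1,3,5-trimethoxybenzene
Product: 5 2-(ethynyloxy)-1,3,5-trimethoxybenzene, via lithium aryloxyacetylide 4 (not isolated)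
Conditions: n-BuLi (2.2 equiv), THF, −78 to −40 °C; H2O, −78 °C
Reagents that add atoms: none
Why: n-BuLi dehydrochlorinates 3 to the chloroalkynyl ether and exchanges the remaining chlorine for lithium (dichlorovinyl ether route to ynol ethers), cold protonation of 4 should give terminal ynol ether 5, which is kept cold in solution and used at once; at −78 °C ring A is not metalated.

Step 3
Reactants: 6 methyl methoxyacetate; 7 benzyl bromide
Product: 9 methyl (Z)-3-(benzyloxy)-2-methoxyprop-2-enoate, via sodium formyl enolate 8 (not isolated)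
Conditions: NaH, HCO2Me, THF, 0 °C to rt; then BnBr, DMF, rt
Reagents that add atoms: methyl formate, COC=O
Why: crossed Claisen formylation (6 has one enolisable carbon, methyl formate none) gives stabilised enolate 8, which should be alkylated on oxygen in DMF because C-alkylation would build a quaternary carbon and forgo the conjugated β-alkoxyacrylate; the Z isomer (ester trans to OBn) is the thermodynamic one, and the geometry is erased when ring B aromatises.

Step 4
Reactants: 9 methyl (Z)-3-(benzyloxy)-2-methoxyprop-2-enoate
Product: 10 (Z)-3-(benzyloxy)-N,2-dimethoxy-N-methylprop-2-enamide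
Conditions: MeNH(OMe)·HCl, i-PrMgCl, THF, −20 to 0 °C; H2O
Reagents that add atoms: N,O-dimethylhydroxylamine hydrochloride, CNOC.Cl
Why: ester aminolysis by the chloromagnesium amide of N,O-dimethylhydroxylamine (Weinreb amide formation) proceeds by 1,2-attack at low temperature, the β-alkoxyacrylate being too poor a Michael acceptor to lose its benzyloxy group by addition–elimination.

Step 5
Reactants: 10 (Z)-3-(benzyloxy)-N,2-dimethoxy-N-methylprop-2-enamide
Product: 11 (Z)-4-(benzyloxy)-3-methoxybut-3-en-2-one
Conditions: MeMgBr, THF, 0 °C; H2O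
Reagents that add atoms: methylmagnesium bromide, C[Mg]Br
Why: Weinreb ketone synthesis, in which the magnesium-chelated tetrahedral adduct stops after one methyl addition and releases the methyl ketone on quench with the enol ether untouched.

Step 6
Reactants: 11 (Z)-4-(benzyloxy)-3-methoxybut-3-en-2-one
Product: 13 (Z)-4-(benzyloxy)-1-diazo-3-methoxybut-3-en-2-one, via trifluoroacetyl diketone 12 (not isolated)
Conditions: LiN(SiMe3)2, THF, −78 °C, then CF3CO2CH2CF3; cold dilute HCl work-up; MsN3, Et3N, H2O, MeCN, rt
Reagents that add atoms: methanesulfonyl azide, CS(=O)(=O)N=[N+]=[N-]; 2,2,2-trifluoroethyl trifluoroacetate, O=C(OCC(F)(F)F)C(F)(F)F (its CF3CO group sits in 12 only)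
Why: the kinetic lithium enolate of 11 (the methyl group is the only enolisable site) is trifluoroacetylated and diketone 12 undergoes Regitz diazo transfer with loss of the trifluoroacetyl group (detrifluoroacetylative diazo transfer), the standard entry to α,β-unsaturated diazomethyl ketones, preferred to acid chloride/diazomethane because it keeps HCl and dipolar cycloaddition away from the enol ether double bond.

Step 7
Reactants: 5 2-(ethynyloxy)-1,3,5-trimethoxybenzene (1.5 equiv); 13 (Z)-4-(benzyloxy)-1-diazo-3-methoxybut-3-en-2-one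
Product: 18 2-(benzyloxy)-3-methoxy-5-(2,4,6-trimethoxyphenoxy)phenol, via vinylketene 14 (not isolated), via cyclobutenone 15 (not isolated), via dienylketene 16 (not isolated), via cyclohexadienone 17 (not isolated)
Conditions: hν (300 nm, Pyrex), degassed ClCH2CH2Cl, rt; then 80 °C
Reagents that add atoms: none
Why: Light expels N2 from 13 and the alkenyl group shifts (photochemical Wolff rearrangement) to give vinylketene 14, which adds across its C=C bond to the ynol ether in a (2+2) cycloaddition, the nucleophilic CH terminus of 5 bonding to the ketene carbonyl carbon (ring B C2–C3) and the aryloxy-bearing carbon to the ketene α-carbon (C1–C6), giving cyclobutenone 15. Four-electron electrocyclic opening of 15, reversible and driven by light or by the 80 °C stage, gives dienylketene 16, and enolisation of the cyclohexadienone 17 formed from it should deliver phenol 18. This is the Danheiser benzannulation in its photo-Wolff variant, known for diazo enones with alkoxy- and siloxyalkynes and applied here to an aryloxyalkyne and a dioxygenated vinylketene. Ring B is closed by a six-electron disrotatory electrocyclisation of 16 that forms C3–C4 between the ketene carbon and the benzyloxy-bearing terminus; the sp3 centres of 15 and 17 vanish on aromatisation, so no stereocentre has to be controlled. The selectivity needed is the orientation of the (2+2) step, which the oxygen-induced polarisation of the ynol ether secures, putting the ring A oxygen on C1 between two C–H and meta to the new C3 hydroxyl, with benzyloxy on C4 and methoxy on C5. The Z enol ether places H, not OBn, on the inside of the closing triene, and any Z/E scrambling under irradiation is harmless because both isomers converge on 18.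

Step 8
Reactants: 18 2-(benzyloxy)-3-methoxy-5-(2,4,6-trimethoxyphenoxy)phenol
Product: 19 2-[4-(benzyloxy)-3,5-dimethoxyphenoxy]-1,3,5-trimethoxybenzene
Conditions: MeI, K2CO3, acetone, reflux
Reagents that add atoms: iodomethane, CI
Why: Williamson O-methylation of the only free phenol, which makes the two meta oxygens of ring B equivalent.

Step 9
Reactants: 19 2-[4-(benzyloxy)-3,5-dimethoxyphenoxy]-1,3,5-trimethoxybenzene
Product: 20 2,6-dimethoxy-4-(2,4,6-trimethoxyphenoxy)phenol
Conditions: H2 (1 atm), 10% Pd/C, EtOAc/MeOH, rt
Reagents that add atoms: none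
Why: catalytic hydrogenolysis of the benzyl ether frees the ring B C4 phenol, aryl methyl ethers and the diaryl ether being inert.

Step 10
Reactants: 21 4-bromo-2,6-dimethoxyphenol; 7 benzyl bromide
Product: 22 2-(benzyloxy)-5-bromo-1,3-dimethoxybenzene
Conditions: K2CO3, DMF, rt
Reagents that add atoms: none
Why: Williamson benzylation of the phenol; the aryl bromide does not react.

Step 11
Reactants: 20 2,6-dimethoxy-4-(2,4,6-trimethoxyphenoxy)phenol; 22 2-(benzyloxy)-5-bromo-1,3-dimethoxybenzene
Product: 23 2-{4-[4-(benzyloxy)-3,5-dimethoxyphenoxy]-3,5-dimethoxyphenoxy}-1,3,5-trimethoxybenzene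
Conditions: CuI (10 mol%), picolinic acid (20 mol%), K3PO4, DMSO, 100 °C
Reagents that add atoms: none
Why: Ullmann-type copper-catalysed O-arylation with picolinic acid as ligand, a system that accepts di-ortho-substituted phenols and electron-rich aryl bromides; the bromide carbon of 22 has no ortho substituent, 20 has no halide and 22 no free OH, so only the ring B–O–ring C bond can form.

Step 12
Reactants: 23 ring A–B–C benzyl ether
Product: 24 4-[2,6-dimethoxy-4-(2,4,6-trimethoxyphenoxy)phenoxy]-2,6-dimethoxyphenol
Conditions: H2 (1 atm), 10% Pd/C, EtOAc/MeOH, rt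
Reagents that add atoms: none
Why: hydrogenolysis of the benzyl ether frees the ring C C4 phenol without touching methyl or diaryl ethers.

Step 13
Reactants: 25 2,3,4-trimethoxyphenol
Product: 26 6-iodo-2,3,4-trimethoxyphenol
Conditions: I2, NaHCO3, THF/H2O, 0 °C to rt
Reagents that add atoms: iodine, II
Why: electrophilic aromatic iodination through the phenoxide; with the para position blocked, iodine should enter ortho to the hydroxyl (C6, also para to the 3-methoxy group) and not at C5, which only methoxy groups activate.

Step 14
Reactants: 26 6-iodo-2,3,4-trimethoxyphenol; 7 benzyl bromide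
Product: 27 2-(benzyloxy)-1-iodo-3,4,5-trimethoxybenzene
Conditions: K2CO3, DMF, rt
Reagents that add atoms: none
Why: Williamson benzylation masks the future ring D C2 oxygen; the aryl iodide is inert.

Step 15
Reactants: 24 ring A–B–C phenol; 27 2-(benzyloxy)-1-iodo-3,4,5-trimethoxybenzene (2 equiv)
Product: 28 ring A–B–C–D benzyl ether (24 O-arylated at the ring C phenol oxygen by the 2-(benzyloxy)-3,4,5-trimethoxyphenyl group)
Conditions: CuI (20 mol%), picolinic acid (40 mol%), K3PO4, DMSO, 100 °C
Reagents that add atoms: none
Why: the same Ullmann etherification, run with an aryl iodide because the reacting carbon has an ortho benzyloxy group; couplings of 2,6-disubstituted phenols with ortho-substituted aryl iodides lie within the scope of CuI/picolinic acid.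

Step 16
Reactants: 28 ring A–B–C–D benzyl ether
Product: 29 ring A–B–C–D phenol (2-hydroxy-3,4,5-trimethoxyphenyl ether of 24, OH on ring D C2)
Conditions: H2 (1 atm), 10% Pd/C, EtOAc/MeOH, rt
Reagents that add atoms: none
Why: hydrogenolysis of the benzyl ether frees the ring D C2 phenol; all other ethers are stable.

Step 17
Reactants: 21 4-bromo-2,6-dimethoxyphenol; 30 (3,4,5-trimethoxyphenyl)boronic acid
Product: 31 5-bromo-1,3-dimethoxy-2-(3,4,5-trimethoxyphenoxy)benzene
Conditions: Cu(OAc)2 (2 equiv), pyridine, 4 Å MS, CH2Cl2, air, rt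
Reagents that add atoms: none
Why: Chan–Lam oxidative O-arylation with divalent copper at room temperature, known to tolerate di-ortho-substituted phenols; the aryl bromide of 21 is inert under these conditions, so the ring E–O–ring F ether forms without self-condensation.

Step 18
Reactants: 29 ring A–B–C–D phenol; 31 5-bromo-1,3-dimethoxy-2-(3,4,5-trimethoxyphenoxy)benzene
Product: 32 pentadeca-O-methyl ether of the target
Conditions: CuI (20 mol%), picolinic acid (40 mol%), K3PO4, DMSO, 110 °C
Reagents that add atoms: none
Why: Ullmann etherification of the ring D phenol (flanked by a methoxy and an aryloxy group) with the ortho-unsubstituted bromide of 31 closes the last ether bond, ring D C2–O–ring E C1.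

Step 19
Reactants: 32 pentadeca-O-methyl ether of the target
Product: 33 CNP0175585.0
Conditions: BBr3 (excess), CH2Cl2, −78 °C to rt; MeOH then H2O, under Ar
Reagents that add atoms: none
Why: Lewis-acid ether cleavage with BBr3 (bromide attacks each O-methyl carbon of the boron-complexed ether by SN2) should remove all fifteen methyl groups, while the five diaryl ether bonds offer no sp3 carbon and survive; quench and isolation are done under argon because the polyphenol is air-sensitive.

**Compound list**
1 | 2,4,6-trimethoxyphenol | COc1cc(OC)c(O)c(OC)c1 | starting material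
2 | trichloroethylene | ClC=C(Cl)Cl | starting material
3 | (E)-2-[(1,2-dichloroethenyl)oxy]-1,3,5-trimethoxybenzene | Cl/C=C(/Cl)Oc1c(OC)cc(OC)cc1OC | intermediate
4 | lithium (2,4,6-trimethoxyphenoxy)acetylide | [Li]C#COc1c(OC)cc(OC)cc1OC | intermediate (not isolated)
5 | 2-(ethynyloxy)-1,3,5-trimethoxybenzene | C#COc1c(OC)cc(OC)cc1OC | intermediate
6 | methyl methoxyacetate | COCC(=O)OC | starting material
7 | benzyl bromide | BrCc1ccccc1 | starting material
8 | sodium enolate of methyl 2-methoxy-3-oxopropanoate (delocalised, geometry not fixed) | [Na+].[O-]C=C(OC)C(=O)OC | intermediate (not isolated)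
9 | methyl (Z)-3-(benzyloxy)-2-methoxyprop-2-enoate | COC(=O)/C(OC)=C/OCc1ccccc1 | intermediate
10 | (Z)-3-(benzyloxy)-N,2-dimethoxy-N-methylprop-2-enamide | CON(C)C(=O)/C(OC)=C/OCc1ccccc1 | intermediate
11 | (Z)-4-(benzyloxy)-3-methoxybut-3-en-2-one | CC(=O)/C(OC)=C/OCc1ccccc1 | intermediate
12 | (Z)-6-(benzyloxy)-1,1,1-trifluoro-5-methoxyhex-5-ene-2,4-dione | O=C(CC(=O)/C(OC)=C/OCc1ccccc1)C(F)(F)F | intermediate (not isolated)
13 | (Z)-4-(benzyloxy)-1-diazo-3-methoxybut-3-en-2-one | [N-]=[N+]=CC(=O)/C(OC)=C/OCc1ccccc1 | intermediate
14 | (Z)-4-(benzyloxy)-3-methoxybuta-1,3-dien-1-one (vinylketene) | O=C=C/C(OC)=C/OCc1ccccc1 | intermediate (not isolated)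
15 | 4-[(Z)-2-(benzyloxy)-1-methoxyethenyl]-3-(2,4,6-trimethoxyphenoxy)cyclobut-2-en-1-one (racemic) | O=C1C=C(Oc2c(OC)cc(OC)cc2OC)C1/C(OC)=C/OCc1ccccc1 | intermediate (not isolated)
16 | (3E,5Z)-6-(benzyloxy)-5-methoxy-3-(2,4,6-trimethoxyphenoxy)hexa-1,3,5-trien-1-one (dienylketene, ketene arm cis to C5 across C3=C4) | O=C=C/C(Oc1c(OC)cc(OC)cc1OC)=C\C(OC)=C\OCc1ccccc1 | intermediate (not isolated)
17 | 6-(benzyloxy)-5-methoxy-3-(2,4,6-trimethoxyphenoxy)cyclohexa-2,4-dien-1-one (racemic keto tautomer of 18) | O=C1C=C(Oc2c(OC)cc(OC)cc2OC)C=C(OC)C1OCc1ccccc1 | intermediate (not isolated)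
18 | 2-(benzyloxy)-3-methoxy-5-(2,4,6-trimethoxyphenoxy)phenol | COc1cc(OC)c(Oc2cc(O)c(OCc3ccccc3)c(OC)c2)c(OC)c1 | intermediate
19 | 2-[4-(benzyloxy)-3,5-dimethoxyphenoxy]-1,3,5-trimethoxybenzene | COc1cc(OC)c(Oc2cc(OC)c(OCc3ccccc3)c(OC)c2)c(OC)c1 | intermediate
20 | 2,6-dimethoxy-4-(2,4,6-trimethoxyphenoxy)phenol | COc1cc(OC)c(Oc2cc(OC)c(O)c(OC)c2)c(OC)c1 | intermediate
21 | 4-bromo-2,6-dimethoxyphenol | COc1cc(Br)cc(OC)c1O | starting material
22 | 2-(benzyloxy)-5-bromo-1,3-dimethoxybenzene | COc1cc(Br)cc(OC)c1OCc1ccccc1 | intermediate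
23 | 2-{4-[4-(benzyloxy)-3,5-dimethoxyphenoxy]-3,5-dimethoxyphenoxy}-1,3,5-trimethoxybenzene | COc1cc(OC)c(Oc2cc(OC)c(Oc3cc(OC)c(OCc4ccccc4)c(OC)c3)c(OC)c2)c(OC)c1 | intermediate
24 | 4-[2,6-dimethoxy-4-(2,4,6-trimethoxyphenoxy)phenoxy]-2,6-dimethoxyphenol | COc1cc(OC)c(Oc2cc(OC)c(Oc3cc(OC)c(O)c(OC)c3)c(OC)c2)c(OC)c1 | intermediate
25 | 2,3,4-trimethoxyphenol | COc1ccc(O)c(OC)c1OC | starting material
26 | 6-iodo-2,3,4-trimethoxyphenol | COc1cc(I)c(O)c(OC)c1OC | intermediate
27 | 2-(benzyloxy)-1-iodo-3,4,5-trimethoxybenzene | COc1cc(I)c(OCc2ccccc2)c(OC)c1OC | intermediate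
28 | ring A–B–C–D benzyl ether (2-(benzyloxy)-3,4,5-trimethoxyphenyl ether of 24) | COc1cc(OC)c(Oc2cc(OC)c(Oc3cc(OC)c(Oc4cc(OC)c(OC)c(OC)c4OCc5ccccc5)c(OC)c3)c(OC)c2)c(OC)c1 | intermediate
29 | ring A–B–C–D phenol (2-hydroxy-3,4,5-trimethoxyphenyl ether of 24) | COc1cc(OC)c(Oc2cc(OC)c(Oc3cc(OC)c(Oc4cc(OC)c(OC)c(OC)c4O)c(OC)c3)c(OC)c2)c(OC)c1 | intermediate
30 | (3,4,5-trimethoxyphenyl)boronic acid | COc1cc(B(O)O)cc(OC)c1OC | starting material
31 | 5-bromo-1,3-dimethoxy-2-(3,4,5-trimethoxyphenoxy)benzene | COc1cc(Oc2c(OC)cc(Br)cc2OC)cc(OC)c1OC | intermediate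
32 | pentadeca-O-methyl ether of the target | COc1cc(OC)c(Oc2cc(OC)c(Oc3cc(OC)c(Oc4cc(OC)c(OC)c(OC)c4Oc4cc(OC)c(Oc5cc(OC)c(OC)c(OC)c5)c(OC)c4)c(OC)c3)c(OC)c2)c(OC)c1 | intermediate
33 | CNP0175585.0 | Oc1cc(O)c(Oc2cc(O)c(Oc3cc(O)c(Oc4cc(O)c(O)c(O)c4Oc4cc(O)c(Oc5cc(O)c(O)c(O)c5)c(O)c4)c(O)c3)c(O)c2)c(O)c1 | target

**Step count**
Total steps: 19. Longest linear sequence: 13 steps (3, 4, 5, 6, 7, 8, 9, 11, 12, 15, 16, 18, 19) from methyl methoxyacetate.

**Steps most likely to fail**

Step 7 (benzannulation). The oxygen-rich vinylketene may dimerise or be consumed unproductively, and the terminal aryl ynol ether may polymerise or absorb the light, before the (2+2) event; the orientation of the cycloaddition could also erode. Fallback: the ring A–O–ring B ether is made by copper-catalysed Ullmann etherification instead. Phenol 1 and bromide 22 (from step 10) with CuI, picolinic acid and K3PO4 in DMSO at 100 °C should give 19 directly. The fallback sets out from 1 and rejoins the route at 19; no compound outside the list is made (F0).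

Step 15 (ring C–O–ring D coupling). C–O bond formation between a di-ortho-substituted phenoxide on a large substrate and an ortho-substituted, electron-rich aryl iodide may be so slow that protodeiodination and phenoxide oxidation win. Fallback: the congested ether is forged first on small fragments by oxidative coupling, and the fragments are then joined at an unhindered bromide. Starting from 27, iodine–magnesium exchange (i-PrMgCl·LiCl, THF, −20 °C), B(OMe)3 and dilute acid should give [2-(benzyloxy)-3,4,5-trimethoxyphenyl]boronic acid F1. Chan–Lam coupling of F1 with phenol 21 (Cu(OAc)2, pyridine, 4 Å MS, CH2Cl2, air, rt) should give 2-[2-(benzyloxy)-3,4,5-trimethoxyphenoxy]-5-bromo-1,3-dimethoxybenzene F2. Ullmann coupling of phenol 20 with F2 (CuI, picolinic acid, K3PO4, DMSO, 100 °C) then gives 28, where the route is rejoined; 22, 23 and 24 are bypassed.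

Step 19 (global demethylation). Cleavage of fifteen ethers may stop short, and the free polyphenol may oxidise or bind irreversibly to the stationary phase during isolation. Fallback: derivatise, purify, release. Starting from 32, the crude BBr3 product is not purified but acetylated (Ac2O, pyridine, rt) to the pentadecaacetate of the target F3, which is chromatographed on silica so that partly methylated material can be separated and recycled. Zemplén deacetylation (catalytic NaOMe, degassed MeOH, rt, Ar, then acidic resin) then returns to the route at 33.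

**Further compounds**
F0 | step 7 | none | none
F1 | step 15 | [2-(benzyloxy)-3,4,5-trimethoxyphenyl]boronic acid | COc1cc(B(O)O)c(OCc2ccccc2)c(OC)c1OC
F2 | step 15 | 2-[2-(benzyloxy)-3,4,5-trimethoxyphenoxy]-5-bromo-1,3-dimethoxybenzene | COc1cc(Br)cc(OC)c1Oc1cc(OC)c(OC)c(OC)c1OCc1ccccc1
F3 | step 19 | pentadecaacetate of the target | CC(=O)Oc1cc(OC(C)=O)c(Oc2cc(OC(C)=O)c(Oc3cc(OC(C)=O)c(Oc4cc(OC(C)=O)c(OC(C)=O)c(OC(C)=O)c4Oc4cc(OC(C)=O)c(Oc5cc(OC(C)=O)c(OC(C)=O)c(OC(C)=O)c5)c(OC(C)=O)c4)c(OC(C)=O)c3)c(OC(C)=O)c2)c(OC(C)=O)c1
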